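In a one-step world, Ry turns into Ji with one constant, and the fraction of Ry left falls by the same factor in each equal stretch of time. So I work with the fraction left, not with the Ji made. The step between Ji and Ry also has a way back, but Ve comes out of it unchanged, so I treat Ji and Ry as exchanging in a pseudo-first-order way. I apply the same rule to the gap between the share of Ji in Ji plus Ry and the plateau of that share.

in all of them: Ve 2.5 mM
- blue: Xi 0.50 M; run made earlier
- violet: Xi 0.75 M; run made earlier
- summer: Xi 0.50 M; everything together in a closed stirred flask, run for 10 min; time 10 min
- autumn: Xi 0.50 M; a single well-mixed tank run continuously and read at steady state, 10 min in it on average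
- winter: Xi 0.50 M (fed, over 8.00 min); a stirred flask in which Xi is dosed at a steady rate over 8.00 min without added volume, worked up at 10 min; time 10 min

- blue (time / min: Ji / %, Ry / %, Xi / %): 0.833: 4.6, 74.1, 13.7; 1.50: 7.8, 79.0, 4.9; 2.50: 11.9, 76.1, 3.6; 3.00: 14.2, 74.9, 3.2; 4.00: 17.2, 70.9, 3.2; 5.00: 20.9, 68.4, 2.4; 6.00: 23.3, 65.5, 2.7
- violet (time / s: Ji / %, Ry / %, Xi / %): 10.0: 0.4, 30.8, 61.2; 15.0: 0.8, 41.2, 49.0; 25.0: 2.6, 55.9, 32.5; 30.0: 2.3, 61.1, 26.0; 40.0: 3.5, 67.6, 17.4; 50.0: 4.0, 71.3, 12.4; 60.0: 5.1, 74.2, 9.6

(standard deviation of a reading: 0.3 percentage points)

- percentages count the Xi that a species holds: one Wa counts as two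
- the stated concentrations are those of everything mixed, before any reaction; amounts are the same in each set-up
- steps under discussion: Xi + Ve <-> Ji + Ve; Ji + Ve <-> Ry + Ve; Ry <-> Xi; 2 Xi -> Wa
- the feed brings no volume worth counting
- the earlier runs were made in a closed, stirred flask

* the set-up with the highest share of Ji in all that became Ji or Ry, at the outlet or at the end ("none" if the first two lie within 2 percentage points) (summer / autumn / winter / none)
* share of Ji in all that became Ji or Ry, at the outlet or at the end, summer
* share of Ji in all that became Ji or Ry, at the outlet or at the end, autumn
* share of Ji in all that became Ji or Ry, at the outlet or at the end, winter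

In blue, Xi is down to 4.9% at 1.50 min, and I let the share start from nothing at time zero. It reads 15.9% at 3.00 min and 26.2% at 6.00 min, each carrying the scatter of 0.3 percentage points in its readings. The two stretches are equal, so the second gain divided by the first is the fraction of the gap left after one stretch, 0.646. As readings from blue, that gives 0.145 min⁻¹, the closing constant, the first-order constant with which the gap shrinks, and a plateau of 45.1%.

Now I reckon each flask by the fraction of the gap left. In summer, the charge has the age 10 min, so the fraction left is 0.234. In the autumn tank, the mean stay is also 10 min. At steady state, the gap closed in the tank per unit time equals the share of Ji that the outflow carries away, so the fraction left is one over one plus constant times stay, 0.407. In winter, the portions are fed evenly and their ages lie between 2.00 min and 10 min, and averaging the fraction left over those ages gives 0.442. By this reckoning summer leaves the smallest gap, and my shares are 34.5% for summer, 26.7% for autumn and 25.2% for winter.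

The forecast, saying that “the late-fed material has less time to convert”, gives other figures, 36%, 29.5% and 26%, with the same winner, summer.

Summer gives 33.3%, autumn 26.6% and winter 24.6%, so summer comes first.

    Xi + Ve ⇌ Ji + Ve, rate k1*[Xi]*[Ve] forward; the back reaction follows from the equilibrium constant (K = 17.0, k = 19.0 M⁻¹ min⁻¹)
    Ji + Ve ⇌ Ry + Ve, rate k2*[Ve]*[Ji] forward; the back reaction follows from the equilibrium constant (K = 1.40, k = 37.0 M⁻¹ min⁻¹)
    Ry ⇌ Xi (k = 0.100 min⁻¹)
    2 Xi → Wa (k = 0.440 M⁻¹ min⁻¹)

The step from two Xi to Wa makes no difference to the summer share, although summer holds 8.70% as Wa at 10.0 min. The closing constant goes once more to the summer flask left until 15 min: the fraction of the gap left is 0.113, which on my plateau means a share of 40.0%, and that flask stands at 38.0%.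

The earlier runs and the new flask come from a simulation for substances that don't exist.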